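**Retrosynthetic overview**

- The C8–C9 bond of the trienamide is made last, by Stille coupling of a ring A (E)-vinylstannane with the (2E,4E)-5-bromopentadienamide of 2-aminocyclopentane-1,3-dione; the alkene C7=C8 is carried as a silylated alkyne until then.
- The C2–N bond comes from copper-catalysed amidation of a 2-iodoenone with (2E,4E,6R)-2,4,6-trimethyldeca-2,4-dienamide (Evans methylation sets C6 of the acyl chain, two Wittig olefinations set the E,E-diene).
- Feature on which the strategy rests: without the C2 nitrogen, ring A (C1 ketone, C2=C3, C4 tertiary carbinol carrying C7, C5 secondary carbinol, C6 methylene) is the formal water adduct across one C=C of a mirror-symmetric 4-hydroxy-4-alkynylcyclohexa-2,5-dienone, with the C4 and C5 oxygens cis.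
- That symmetry is broken by a boron-tethered oxa-Michael addition of the C4 hydroxyl (as its phenylboronic hemiester) onto one enone arm under a chiral amine–thiourea, setting C4 and C5 together; the quinol comes from acetylide addition to p-benzoquinone mono(dimethyl ketal).
- Ring order: the ring A carbocycle and the cyclopentenone are bought; the only rings formed are the dioxaborolane (key step) and the temporary dioxolane that replaces it.

Key step: step 3

**Remarks**

- Locants: C1 ring ketone, C2 nitrogen-bearing carbon, C3, C4 tertiary carbinol, C5 secondary carbinol, C6 CH2; C7–C13 the trienamide chain from C4.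
- Assumption: the sense of induction of the quinine-derived catalyst on this substrate cannot be assigned in advance. If the first run shows the opposite sense, the quinidine-derived pseudoenantiomer is used and nothing else changes.
- Glutaconaldehyde potassium salt is taken as a commercial reagent.

**Route**

Step 1
Reactants: 1 (triisopropylsilyl)acetylene; 2 4,4-dimethoxycyclohexa-2,5-dien-1-one
Product: 4 4,4-dimethoxy-1-[(triisopropylsilyl)ethynyl]cyclohexa-2,5-dien-1-ol, via lithium (triisopropylsilyl)acetylide 3 (not isolated)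
Conditions: n-BuLi, THF, −78 °C; then 2, −78 → −40 °C; aq. NH4Cl
Reagents that add atoms: none
Why: Deprotonation gives acetylide 3, which adds 1,2 to the single carbonyl of the quinone monoketal (acetylide addition to a cross-conjugated dienone); no stereocentre arises because the carbinol carbon lies on the mirror plane.

Step 2
Reactants: 4 4,4-dimethoxy-1-[(triisopropylsilyl)ethynyl]cyclohexa-2,5-dien-1-ol
Product: 5 4-hydroxy-4-[(triisopropylsilyl)ethynyl]cyclohexa-2,5-dien-1-one
Conditions: p-TsOH·H2O (cat.), acetone/H2O, rt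
Reagents that add atoms: water, O
Why: Acid-catalysed ketal hydrolysis through a resonance-stabilised oxocarbenium ion unmasks the dienone, and this addition/hydrolysis pair is preferred to oxidative dearomatisation of a 4-alkynylphenol because it does not expose the alkyne to a hypervalent iodine oxidant.

Step 3
Reactants: 5 4-hydroxy-4-[(triisopropylsilyl)ethynyl]cyclohexa-2,5-dien-1-one; 6 phenylboronic acid
Product: 8 (3aR,7aR)-2-phenyl-7a-[(triisopropylsilyl)ethynyl]-3a,7a-dihydro-1,3,2-benzodioxaborol-5(4H)-one, via phenylboronic hemiester of the quinol 7 (not isolated)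
Conditions: 9-amino(9-deoxy)epiquinine 3,5-bis(trifluoromethyl)phenyl thiourea (10–20 mol %), 4 Å molecular sieves, toluene, rt
Reagents that add atoms: none
Why: The tertiary hydroxyl of 5 condenses reversibly with phenylboronic acid to hemiester 7; the quinuclidine nitrogen of the catalyst coordinates boron and so raises the nucleophilicity of the remaining B–OH oxygen, the thiourea hydrogen-bonds the dienone carbonyl, and the oxygen adds to C5 of one enone arm, the enolate being protonated at C6. The closest known reaction type is the amine–thiourea-catalysed oxa-Michael addition of boronic acid hemiesters of γ-hydroxy enones, used here on a 4-hydroxycyclohexa-2,5-dienone in the manner of desymmetrising conjugate additions of tethered oxygen nucleophiles to such dienones. The dioxaborolane (C4, O, B, O, C5) closes 5-exo-trig, and a five-membered ring fused to the cyclohexenone can only be cis-fused, so the C5 oxygen necessarily arrives on the face of the C4 oxygen. C4, prochiral in 5, and C5 become stereogenic in the same event and are both fixed by the catalyst's choice between the two enantiotopic arms, which should give (3aR,7aR)-8. The step needs enantiotopic-group selectivity and mono-addition: the mirror plane of 5 leaves the chiral catalyst as the only differentiating element, and once boron carries two ring oxygens no B–OH is left to attack the second arm, which survives as the C2=C3 enone needed for amidation.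

Step 4
Reactants: 8 (3aR,7aR)-2-phenyl-7a-[(triisopropylsilyl)ethynyl]-3a,7a-dihydro-1,3,2-benzodioxaborol-5(4H)-one
Product: 9 (4R,5R)-4,5-dihydroxy-4-[(triisopropylsilyl)ethynyl]cyclohex-2-en-1-one
Conditions: 30% aq. H2O2, pH 7 phosphate buffer, THF, 0 °C; aq. Na2S2O3
Reagents that add atoms: none
Why: Oxidation of the boron–carbon bond (phenyl migration from boron to oxygen) and hydrolysis of the borate free the cis-diol at neutral pH, where hydroperoxide anion is too scarce for Weitz–Scheffer epoxidation of the enone and the β-hydroxy ketone should not lose the C5 oxygen by retro-addition.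

Step 5
Reactants: 9 (4R,5R)-4,5-dihydroxy-4-[(triisopropylsilyl)ethynyl]cyclohex-2-en-1-one
Product: 10 (3aR,7aR)-2,2-dimethyl-7a-[(triisopropylsilyl)ethynyl]-3a,7a-dihydro-1,3-benzodioxol-5(4H)-one
Conditions: 2,2-dimethoxypropane, PPTS (cat.), CH2Cl2, rt
Reagents that add atoms: 2,2-dimethoxypropane, COC(C)(C)OC
Why: Acid-catalysed transketalisation (acetonide protection) ties the cis-diol into a dioxolane that, unlike the aryl boronate, is inert to the copper and palladium chemistry ahead.

Step 6
Reactants: 10 (3aR,7aR)-2,2-dimethyl-7a-[(triisopropylsilyl)ethynyl]-3a,7a-dihydro-1,3-benzodioxol-5(4H)-one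
Product: 11 (3aR,7aR)-6-iodo-2,2-dimethyl-7a-[(triisopropylsilyl)ethynyl]-3a,7a-dihydro-1,3-benzodioxol-5(4H)-one
Conditions: I2, pyridine/CH2Cl2, 0 °C → rt; aq. Na2S2O3
Reagents that add atoms: iodine, II
Why: α-Iodination of the enone by pyridine conjugate addition at C3, iodination of the enolate at C2 and loss of pyridinium (Baylis–Hillman-type addition–elimination) functionalises the only vinylic α-position under non-basic conditions.

Step 7
Reactants: 12 (R)-4-benzyloxazolidin-2-one; 13 hexanoyl chloride
Product: 14 (R)-4-benzyl-3-hexanoyloxazolidin-2-one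
Conditions: Et3N, DMAP (cat.), CH2Cl2, 0 °C → rt
Reagents that add atoms: none
Why: DMAP-catalysed N-acylation of the oxazolidinone by the acid chloride attaches the auxiliary.

Step 8
Reactants: 14 (R)-4-benzyl-3-hexanoyloxazolidin-2-one
Product: 16 (R)-4-benzyl-3-[(2R)-2-methylhexanoyl]oxazolidin-2-one, via sodium (Z)-enolate of the imide 15 (not isolated)
Conditions: NaN(SiMe3)2, THF, −78 °C; then MeI, −78 °C
Reagents that add atoms: iodomethane, CI
Why: Evans asymmetric alkylation, in which the chelated (Z)-enolate 15 is methylated on the face away from the benzyl group, which with the (R)-auxiliary gives the (2R)-methyl centre.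

Step 9
Reactants: 16 (R)-4-benzyl-3-[(2R)-2-methylhexanoyl]oxazolidin-2-one
Product: 17 (R)-2-methylhexan-1-ol
Conditions: LiBH4, H2O (1 equiv), Et2O, 0 °C; aq. NaOH
Reagents that add atoms: none
Why: Reductive cleavage of the imide at the exocyclic carbonyl by LiBH4 releases the primary alcohol without touching the α-stereocentre and returns the auxiliary.

Step 10
Reactants: 17 (R)-2-methylhexan-1-ol; 18 ethyl 2-(triphenylphosphoranylidene)propanoate
Product: 20 ethyl (2E,4R)-2,4-dimethyloct-2-enoate, via (R)-2-methylhexanal 19 (not isolated)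
Conditions: Dess–Martin periodinane, NaHCO3, CH2Cl2, 0 °C → rt; then 18, rt
Reagents that add atoms: none
Why: Dess–Martin oxidation followed in the same flask by Wittig olefination with the stabilised α-methyl ylide avoids handling the volatile, epimerisable aldehyde 19 and should give the (E)-trisubstituted enoate.

Step 11
Reactants: 20 ethyl (2E,4R)-2,4-dimethyloct-2-enoate
Product: 21 (2E,4R)-2,4-dimethyloct-2-en-1-ol
Conditions: diisobutylaluminium hydride (iBu2AlH), CH2Cl2, −78 °C; aq. potassium sodium tartrate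
Reagents that add atoms: none
Why: 1,2-Reduction of the conjugated ester by the aluminium hydride gives the allylic alcohol without affecting alkene geometry.

Step 12
Reactants: 21 (2E,4R)-2,4-dimethyloct-2-en-1-ol; 18 ethyl 2-(triphenylphosphoranylidene)propanoate
Product: 23 ethyl (2E,4E,6R)-2,4,6-trimethyldeca-2,4-dienoate, via (2E,4R)-2,4-dimethyloct-2-enal 22 (not isolated)
Conditions: MnO2, CH2Cl2, rt; filter; then 18, toluene, 90 °C
Reagents that add atoms: none
Why: Allylic oxidation with MnO2 and a second Wittig olefination with the same stabilised ylide extend the chain to the dienoate, the ylide again favouring the (E)-trisubstituted alkene.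

Step 13
Reactants: 23 ethyl (2E,4E,6R)-2,4,6-trimethyldeca-2,4-dienoate
Product: 24 (2E,4E,6R)-2,4,6-trimethyldeca-2,4-dienoic acid
Conditions: LiOH, THF/MeOH/H2O, 40 °C; then 1 M HCl
Reagents that add atoms: lithium hydroxide, [Li+].[OH-]
Why: Saponification of the conjugated ester, with the C6 stereocentre remote from any acidic position.

Step 14
Reactants: 24 (2E,4E,6R)-2,4,6-trimethyldeca-2,4-dienoic acid
Product: 26 (2E,4E,6R)-2,4,6-trimethyldeca-2,4-dienamide, via (2E,4E,6R)-2,4,6-trimethyldeca-2,4-dienoyl chloride 25 (not isolated)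
Conditions: (COCl)2, DMF (cat.), CH2Cl2, 0 °C → rt; evaporate; then NH3 (0.5 M in dioxane), THF, 0 °C
Reagents that add atoms: ammonia, N
Why: Acid chloride formation and ammonolysis give the primary amide needed as the nitrogen nucleophile.

Step 15
Reactants: 11 (3aR,7aR)-6-iodo-2,2-dimethyl-7a-[(triisopropylsilyl)ethynyl]-3a,7a-dihydro-1,3-benzodioxol-5(4H)-one; 26 (2E,4E,6R)-2,4,6-trimethyldeca-2,4-dienamide
Product: 27 (2E,4E,6R)-N-[(3aR,7aR)-2,2-dimethyl-5-oxo-7a-[(triisopropylsilyl)ethynyl]-3a,4,5,7a-tetrahydro-1,3-benzodioxol-6-yl]-2,4,6-trimethyldeca-2,4-dienamide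
Conditions: CuI (10 mol %), N,N'-dimethylethylenediamine (20 mol %), K2CO3, toluene, 70 °C
Reagents that add atoms: none
Why: Copper-catalysed Goldberg-type N-vinylation of a primary amide, in which the diamine-ligated copper amidate inserts into the activated C2–I bond and reductive elimination forms the enamide, the silyl cap keeping the alkyne out of copper acetylide chemistry.

Step 16
Reactants: 27 (2E,4E,6R)-N-[(3aR,7aR)-2,2-dimethyl-5-oxo-7a-[(triisopropylsilyl)ethynyl]-3a,4,5,7a-tetrahydro-1,3-benzodioxol-6-yl]-2,4,6-trimethyldeca-2,4-dienamide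
Product: 28 (2E,4E,6R)-N-[(3R,4R)-3,4-dihydroxy-6-oxo-3-[(triisopropylsilyl)ethynyl]cyclohex-1-en-1-yl]-2,4,6-trimethyldeca-2,4-dienamide
Conditions: TFA/H2O, CH2Cl2, 0 °C → rt
Reagents that add atoms: none
Why: Aqueous acid hydrolysis of the dioxolane via the isopropylidene oxocarbenium ion is placed here, before the acid-sensitive trienyl carbinol exists, because the propargylic carbinol and the 2-amidoenone should not ionise under these conditions.

Step 17
Reactants: 28 (2E,4E,6R)-N-[(3R,4R)-3,4-dihydroxy-6-oxo-3-[(triisopropylsilyl)ethynyl]cyclohex-1-en-1-yl]-2,4,6-trimethyldeca-2,4-dienamide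
Product: 29 (2E,4E,6R)-N-[(3R,4R)-3-ethynyl-3,4-dihydroxy-6-oxocyclohex-1-en-1-yl]-2,4,6-trimethyldeca-2,4-dienamide
Conditions: Bu4NF, AcOH, THF, 0 °C
Reagents that add atoms: none
Why: Fluoride-induced cleavage of the C(sp)–Si bond (protodesilylation), buffered with acetic acid so that the β-hydroxy ketone is not exposed to basic fluoride.

Step 18
Reactants: 29 (2E,4E,6R)-N-[(3R,4R)-3-ethynyl-3,4-dihydroxy-6-oxocyclohex-1-en-1-yl]-2,4,6-trimethyldeca-2,4-dienamide
Product: 30 (2E,4E,6R)-N-[(3R,4R)-3,4-dihydroxy-6-oxo-3-[(E)-2-(tributylstannyl)ethenyl]cyclohex-1-en-1-yl]-2,4,6-trimethyldeca-2,4-dienamide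
Conditions: Bu3SnH (slow addition), Pd(PPh3)2Cl2 (5 mol %), THF, 0 °C
Reagents that add atoms: tributyltin hydride, CCCC[SnH](CCCC)CCCC
Why: Palladium-catalysed syn-hydrostannylation of the terminal alkyne, in which the fully substituted C4 should steer tin to the terminal carbon and so give the (E)-vinylstannane.

Step 19
Reactants: 31 cyclopentane-1,3-dione
Product: 32 2-(hydroxyimino)cyclopentane-1,3-dione
Conditions: NaNO2, aq. HCl, 0 °C
Reagents that add atoms: sodium nitrite, [Na+].[O-]N=O
Why: Nitrosation of the doubly activated C2 methylene of the 1,3-dione and tautomerisation to the oxime.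

Step 20
Reactants: 32 2-(hydroxyimino)cyclopentane-1,3-dione
Product: 33 2-amino-3-hydroxycyclopent-2-en-1-one hydrochloride
Conditions: H2 (1 atm), 10% Pd on carbon, HCl, MeOH, rt
Reagents that add atoms: hydrogen chloride, Cl
Why: Catalytic hydrogenation of the oxime to the amine in acid, which traps the enolised aminodione as its stable hydrochloride.

Step 21
Reactants: 34 glutaconaldehyde potassium salt
Product: 35 (2E,4E)-5-bromopenta-2,4-dienal
Conditions: Ph3PBr2, CH2Cl2, 0 °C → rt; then I2 (cat.), light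
Reagents that add atoms: triphenylphosphine dibromide, BrP(Br)(c1ccccc1)(c1ccccc1)c1ccccc1
Why: Phosphonium activation of the enolate oxygen and vinylogous addition–elimination by bromide convert the vinylogous carboxylate into the bromodienal, with iodine-catalysed equilibration to the (2E,4E)-isomer.

Step 22
Reactants: 35 (2E,4E)-5-bromopenta-2,4-dienal
Product: 36 (2E,4E)-5-bromopenta-2,4-dienoic acid
Conditions: NaClO2, NaH2PO4, 2-methylbut-2-ene, t-BuOH/H2O, 0 °C → rt
Reagents that add atoms: sodium chlorite, [Na+].[O-]Cl=O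
Why: Pinnick oxidation of the aldehyde to the acid, hypochlorite being scavenged by the alkene additive so that the bromodiene is left intact.

Step 23
Reactants: 36 (2E,4E)-5-bromopenta-2,4-dienoic acid; 33 2-amino-3-hydroxycyclopent-2-en-1-one hydrochloride
Product: 38 (2E,4E)-5-bromo-N-(2-hydroxy-5-oxocyclopent-1-en-1-yl)penta-2,4-dienamide, via (2E,4E)-5-bromopenta-2,4-dienoyl chloride 37 (not isolated)
Conditions: (COCl)2, DMF (cat.), CH2Cl2, 0 °C; evaporate; then 33, Et3N, CH2Cl2/DMF, 0 °C → rt; aq. NaHCO3
Reagents that add atoms: none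
Why: Acid chloride formation and N-acylation of the liberated amine, any enol ester formed at the ring oxygen being cleaved in the mildly basic work-up.

Step 24
Reactants: 30 (2E,4E,6R)-N-[(3R,4R)-3,4-dihydroxy-6-oxo-3-[(E)-2-(tributylstannyl)ethenyl]cyclohex-1-en-1-yl]-2,4,6-trimethyldeca-2,4-dienamide; 38 (2E,4E)-5-bromo-N-(2-hydroxy-5-oxocyclopent-1-en-1-yl)penta-2,4-dienamide
Product: 39 (2E,4E,6R)-N-[(3S,4R)-3,4-dihydroxy-3-[(1E,3E,5E)-7-[(2-hydroxy-5-oxocyclopent-1-en-1-yl)amino]-7-oxohepta-1,3,5-trien-1-yl]-6-oxocyclohex-1-en-1-yl]-2,4,6-trimethyldeca-2,4-dienamide (CNP0117968.3)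
Conditions: Pd(MeCN)2Cl2 (10 mol %), DMF, rt, dark
Reagents that add atoms: none
Why: Stille cross-coupling of the vinylstannane with the bromodiene joins C8 to C9 with retention of both alkene geometries under neutral conditions at room temperature, so the all-E trienamide should form without any protecting-group step after it.

**Compound list**

1 | (triisopropylsilyl)acetylene | C#C[Si](C(C)C)(C(C)C)C(C)C | starting material
2 | 4,4-dimethoxycyclohexa-2,5-dien-1-one | COC1(OC)C=CC(=O)C=C1 | starting material
3 | lithium (triisopropylsilyl)acetylide | [Li]C#C[Si](C(C)C)(C(C)C)C(C)C | intermediate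
4 | 4,4-dimethoxy-1-[(triisopropylsilyl)ethynyl]cyclohexa-2,5-dien-1-ol | COC1(OC)C=CC(O)(C#C[Si](C(C)C)(C(C)C)C(C)C)C=C1 | intermediate
5 | 4-hydroxy-4-[(triisopropylsilyl)ethynyl]cyclohexa-2,5-dien-1-one | O=C1C=CC(O)(C#C[Si](C(C)C)(C(C)C)C(C)C)C=C1 | intermediate
6 | phenylboronic acid | OB(O)c1ccccc1 | starting material
7 | phenylboronic hemiester of quinol 5 at the C4 oxygen | O=C1C=CC(OB(O)c2ccccc2)(C#C[Si](C(C)C)(C(C)C)C(C)C)C=C1 | intermediate
8 | (3aR,7aR)-2-phenyl-7a-[(triisopropylsilyl)ethynyl]-3a,7a-dihydro-1,3,2-benzodioxaborol-5(4H)-one (cis-fused) | O=C1C=C[C@]2(C#C[Si](C(C)C)(C(C)C)C(C)C)OB(c3ccccc3)O[C@@H]2C1 | intermediate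
9 | (4R,5R)-4,5-dihydroxy-4-[(triisopropylsilyl)ethynyl]cyclohex-2-en-1-one (cis-diol) | O=C1C=C[C@@](O)(C#C[Si](C(C)C)(C(C)C)C(C)C)[C@H](O)C1 | intermediate
10 | (3aR,7aR)-2,2-dimethyl-7a-[(triisopropylsilyl)ethynyl]-3a,7a-dihydro-1,3-benzodioxol-5(4H)-one | O=C1C=C[C@]2(C#C[Si](C(C)C)(C(C)C)C(C)C)OC(C)(C)O[C@@H]2C1 | intermediate
11 | (3aR,7aR)-6-iodo-2,2-dimethyl-7a-[(triisopropylsilyl)ethynyl]-3a,7a-dihydro-1,3-benzodioxol-5(4H)-one | O=C1C(I)=C[C@]2(C#C[Si](C(C)C)(C(C)C)C(C)C)OC(C)(C)O[C@@H]2C1 | intermediate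
12 | (R)-4-benzyloxazolidin-2-one | O=C1N[C@H](Cc2ccccc2)CO1 | starting material
13 | hexanoyl chloride | CCCCCC(Cl)=O | starting material
14 | (R)-4-benzyl-3-hexanoyloxazolidin-2-one | CCCCCC(=O)N1[C@H](Cc2ccccc2)COC1=O | intermediate
15 | sodium (Z)-enolate of imide 14 | CCCC/C=C(\[O-])N1[C@H](Cc2ccccc2)COC1=O.[Na+] | intermediate
16 | (R)-4-benzyl-3-[(2R)-2-methylhexanoyl]oxazolidin-2-one | CCCC[C@@H](C)C(=O)N1[C@H](Cc2ccccc2)COC1=O | intermediate
17 | (R)-2-methylhexan-1-ol | CCCC[C@@H](C)CO | intermediate
18 | ethyl 2-(triphenylphosphoranylidene)propanoate | CCOC(=O)C(C)=P(c1ccccc1)(c1ccccc1)c1ccccc1 | starting material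
19 | (R)-2-methylhexanal | CCCC[C@@H](C)C=O | intermediate
20 | ethyl (2E,4R)-2,4-dimethyloct-2-enoate | CCCC[C@@H](C)/C=C(\C)C(=O)OCC | intermediate
21 | (2E,4R)-2,4-dimethyloct-2-en-1-ol | CCCC[C@@H](C)/C=C(\C)CO | intermediate
22 | (2E,4R)-2,4-dimethyloct-2-enal | CCCC[C@@H](C)/C=C(\C)C=O | intermediate
23 | ethyl (2E,4E,6R)-2,4,6-trimethyldeca-2,4-dienoate | CCCC[C@@H](C)/C=C(C)/C=C(\C)C(=O)OCC | intermediate
24 | (2E,4E,6R)-2,4,6-trimethyldeca-2,4-dienoic acid | CCCC[C@@H](C)/C=C(C)/C=C(\C)C(=O)O | intermediate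
25 | (2E,4E,6R)-2,4,6-trimethyldeca-2,4-dienoyl chloride | CCCC[C@@H](C)/C=C(C)/C=C(\C)C(Cl)=O | intermediate
26 | (2E,4E,6R)-2,4,6-trimethyldeca-2,4-dienamide | CCCC[C@@H](C)/C=C(C)/C=C(\C)C(N)=O | intermediate
27 | (2E,4E,6R)-N-[(3aR,7aR)-2,2-dimethyl-5-oxo-7a-[(triisopropylsilyl)ethynyl]-3a,4,5,7a-tetrahydro-1,3-benzodioxol-6-yl]-2,4,6-trimethyldeca-2,4-dienamide | CCCC[C@@H](C)/C=C(C)/C=C(\C)C(=O)NC1=C[C@]2(C#C[Si](C(C)C)(C(C)C)C(C)C)OC(C)(C)O[C@@H]2CC1=O | intermediate
28 | (2E,4E,6R)-N-[(3R,4R)-3,4-dihydroxy-6-oxo-3-[(triisopropylsilyl)ethynyl]cyclohex-1-en-1-yl]-2,4,6-trimethyldeca-2,4-dienamide | CCCC[C@@H](C)/C=C(C)/C=C(\C)C(=O)NC1=C[C@@](O)(C#C[Si](C(C)C)(C(C)C)C(C)C)[C@H](O)CC1=O | intermediate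
29 | (2E,4E,6R)-N-[(3R,4R)-3-ethynyl-3,4-dihydroxy-6-oxocyclohex-1-en-1-yl]-2,4,6-trimethyldeca-2,4-dienamide | CCCC[C@@H](C)/C=C(C)/C=C(\C)C(=O)NC1=C[C@@](O)(C#C)[C@H](O)CC1=O | intermediate
30 | (2E,4E,6R)-N-[(3R,4R)-3,4-dihydroxy-6-oxo-3-[(E)-2-(tributylstannyl)ethenyl]cyclohex-1-en-1-yl]-2,4,6-trimethyldeca-2,4-dienamide | CCCC[C@@H](C)/C=C(C)/C=C(\C)C(=O)NC1=C[C@@](O)(/C=C/[Sn](CCCC)(CCCC)CCCC)[C@H](O)CC1=O | intermediate
31 | cyclopentane-1,3-dione | O=C1CCC(=O)C1 | starting material
32 | 2-(hydroxyimino)cyclopentane-1,3-dione | O=C1CCC(=O)C1=NO | intermediate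
33 | 2-amino-3-hydroxycyclopent-2-en-1-one hydrochloride | NC1=C(O)CCC1=O.Cl | intermediate
34 | glutaconaldehyde potassium salt | [K+].[O-]/C=C/C=C/C=O | starting material
35 | (2E,4E)-5-bromopenta-2,4-dienal | Br/C=C/C=C/C=O | intermediate
36 | (2E,4E)-5-bromopenta-2,4-dienoic acid | Br/C=C/C=C/C(=O)O | intermediate
37 | (2E,4E)-5-bromopenta-2,4-dienoyl chloride | Br/C=C/C=C/C(Cl)=O | intermediate
38 | (2E,4E)-5-bromo-N-(2-hydroxy-5-oxocyclopent-1-en-1-yl)penta-2,4-dienamide | Br/C=C/C=C/C(=O)NC1=C(O)CCC1=O | intermediate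
39 | (2E,4E,6R)-N-[(3S,4R)-3,4-dihydroxy-3-[(1E,3E,5E)-7-[(2-hydroxy-5-oxocyclopent-1-en-1-yl)amino]-7-oxohepta-1,3,5-trien-1-yl]-6-oxocyclohex-1-en-1-yl]-2,4,6-trimethyldeca-2,4-dienamide | CCCC[C@@H](C)/C=C(C)/C=C(\C)C(=O)NC1=C[C@@](O)(/C=C/C=C/C=C/C(=O)NC2=C(O)CCC2=O)[C@H](O)CC1=O | target

**Step count**

- Total step count: 24.
- Longest linear sequence: 13 steps (12 and 13 through steps 7–14 to amide 26, then steps 15–18 and 24 to 39).
- The ring A line from 1 and 2 is 11 steps (steps 1–6, 15–18, 24).

**Three steps most likely to fail**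

Step 3 (key step). The catalyst may discriminate poorly between the two enantiotopic enone arms. Hemiester formation at the hindered tertiary hydroxyl may also be slow enough for an uncatalysed or reversible pathway to erode the enantiomeric purity. The fallback keeps the tethered oxa-Michael logic but changes tether and activation mode. It sets out from 5, which is treated with acetaldehyde and a chiral BINOL-derived phosphoric acid (3,3'-bis(2,4,6-triisopropylphenyl) type, antipode chosen after a first run) in an acetalisation/oxa-Michael cascade. The hemiacetal oxygen adds to one arm under Brønsted acid control and should give (2S,3aR,7aR)-2-methyl-7a-[(triisopropylsilyl)ethynyl]-3a,7a-dihydro-1,3-benzodioxol-5(4H)-one F1, drawn as the exo-methyl epimer (the acetal carbon is later removed, so its configuration is immaterial). Hydrolysis of the ethylidene acetal in aqueous acetic acid returns to the route at diol 9.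

Step 15. Base-induced β-elimination of the C5 oxygen (opening of the dioxolane from the C6 enolate, which would erase the C5 stereocentre) may outrun a slow C–N coupling at the hindered iodoenone, or the iodide may be reduced off. The fallback forms the amide bond by acylation instead of N-vinylation and sets out from 10:
- Weitz–Scheffer epoxidation (t-BuOOH, DBU, CH2Cl2, 0 °C) should give the 2,3-epoxy ketone of 10 F2, drawn with the oxirane anti to the dioxolane; either face serves because both new centres are lost again.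
- Sodium azide with NH4Cl in MeOH/H2O opens the epoxide at C2, and dehydration gives (3aR,7aR)-6-azido-2,2-dimethyl-7a-[(triisopropylsilyl)ethynyl]-3a,7a-dihydro-1,3-benzodioxol-5(4H)-one F3.
- Staudinger reduction (PPh3, THF/H2O) gives (3aR,7aR)-6-amino-2,2-dimethyl-7a-[(triisopropylsilyl)ethynyl]-3a,7a-dihydro-1,3-benzodioxol-5(4H)-one F4.
- Acylation of F4 with acid chloride 25 (pyridine, CH2Cl2, 0 °C) comes back to the route at 27.

Step 18. Tin may be delivered to the internal carbon, the tin hydride/palladium system may reduce the amidoenone in conjugate fashion, or the stannane may protodestannylate on purification. The fallback replaces hydrometallation and Stille coupling by semi-hydrogenation and Heck coupling and sets out from 29. Hydrogenation over Pd/CaCO3 poisoned with Pb(OAc)2 and quinoline should give (2E,4E,6R)-N-[(3S,4R)-3-ethenyl-3,4-dihydroxy-6-oxocyclohex-1-en-1-yl]-2,4,6-trimethyldeca-2,4-dienamide F5. Heck coupling of F5 with bromodiene 38 (Pd(OAc)2, P(o-tol)3, Ag2CO3, DMF, 50 °C) then comes back to the route directly at 39. Because C4 carries no hydrogen, β-hydride elimination can only regenerate the C7=C8 alkene, which should form with E geometry.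

**Further compounds**

F1 | step 3 | (2S,3aR,7aR)-2-methyl-7a-[(triisopropylsilyl)ethynyl]-3a,7a-dihydro-1,3-benzodioxol-5(4H)-one | O=C1C=C[C@]2(C#C[Si](C(C)C)(C(C)C)C(C)C)O[C@@H](C)O[C@@H]2C1
F2 | step 15 | 2,3-epoxy ketone of 10, oxirane anti to the dioxolane | O=C1[C@H]2O[C@H]2[C@]3(C#C[Si](C(C)C)(C(C)C)C(C)C)OC(C)(C)O[C@@H]3C1
F3 | step 15 | (3aR,7aR)-6-azido-2,2-dimethyl-7a-[(triisopropylsilyl)ethynyl]-3a,7a-dihydro-1,3-benzodioxol-5(4H)-one | [N-]=[N+]=NC1=C[C@]2(C#C[Si](C(C)C)(C(C)C)C(C)C)OC(C)(C)O[C@@H]2CC1=O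
F4 | step 15 | (3aR,7aR)-6-amino-2,2-dimethyl-7a-[(triisopropylsilyl)ethynyl]-3a,7a-dihydro-1,3-benzodioxol-5(4H)-one | NC1=C[C@]2(C#C[Si](C(C)C)(C(C)C)C(C)C)OC(C)(C)O[C@@H]2CC1=O
F5 | step 18 | (2E,4E,6R)-N-[(3S,4R)-3-ethenyl-3,4-dihydroxy-6-oxocyclohex-1-en-1-yl]-2,4,6-trimethyldeca-2,4-dienamide | CCCC[C@@H](C)/C=C(C)/C=C(\C)C(=O)NC1=C[C@@](O)(C=C)[C@H](O)CC1=O
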